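(The data are simulated with constants of no real substance.)

A reaction still consuming starting material cannot show a flat line, yet both earlier runs come close to one.

| setting | north-east | south-east | flask |
|---|---|---|---|
| starting material | 0.13 M | 0.13 M | 0.13 M |
| gas phase | 12 mM (held) | 12 mM (held) | 12 mM (held) |
| free catalyst | 13 mM | 21 mM | 9.4 mM |
| remark | run made earlier | run made earlier |  |
| time |  |  | 80 min |

| run | time / min | target / % | starting material / % |
|---|---|---|---|
| north-east | 15.0 | 33.2 | 52.5 |
| north-east | 30.0 | 34.2 | 43.4 |
| north-east | 40.0 | 32.5 | 42.1 |
| north-east | 60.0 | 25.5 | 41.6 |
| north-east | 80.0 | 19.2 | 42.3 |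
| north-east | 90.0 | 17.6 | 41.8 |
| south-east | 5.00 | 18.4 | 70.7 |
| south-east | 15.0 | 38.7 | 40.9 |
| south-east | 25.0 | 45.2 | 29.3 |
| south-east | 40.0 | 42.4 | 22.8 |
| south-east | 60.0 | 34.8 | 20.4 |
| south-east | 80.0 | 28.1 | 19.5 |
| south-east | 90.0 | 22.9 | 19.0 |

(each reading ± 0.5 percentage points)

- at the start none of the gas phase is in solution

- amber: doubling the transfer coefficient of the gas phase, all else as stated
- ochre: doubling the saturation concentration of gas phase, all else as stated
- teal: doubling the amount of free catalyst, all else as stated

1. target at 80 min, in percent of the starting material charged
2. the change that raises the amount of target at 80 min, in percent of the starting material charged most ("none" if none brings more than 2 percentage points) (amber / ochre / teal / none)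
3. amount of target at 80 min, in percent of the starting material charged, after teal

I read the starting-material columns first. The north-east run stands at 41.6 % at 60.0 min and 41.8 % at 90.0 min, and the south-east run creeps from 19.5 % to 19.0 % over its last readings, so I take the catalyst to be a store that stops working. I therefore count turnovers. Per catalyst charged, the north-east run consumes 5.82 of starting material and the south-east run 5.01, so the count is higher at the lower charge. A straight line through these gives 6.18 for the flask. This turnover count, starting material consumed per catalyst charged, is what I carry.

In both runs target falls over the last readings while starting material hardly moves, so target is being lost. At 80 min target is 0.333 of the consumed starting material in the north-east run and 0.349 in the south-east run. So I expect the flask to consume 44.7 % of its charge and hold 15.2 % of target. The same line gives 25.8 % after teal. The runs hold the gas at one value, so I have no reading for amber or ochre.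

The forecast gives 14.7 %, and 25.3 % after teal, and it names teal, reasoning “More gas probably kills the catalyst faster”. My figures stand above these.

The flask gives 15.8 %, and 25.1 % after teal. The best change is ochre, worth 22 percentage points, against 9.4 points for amber and 9.2 points for teal.

    gas phase ⇌ dissolved gas, rate k1*(csat - [dissolved gas]) (kL = 0.490 min⁻¹)
    target → over-reaction product (k = 0.0130 min⁻¹)
    starting material + free catalyst → spent catalyst (k = 2.10 M⁻¹ min⁻¹)
    starting material + dissolved gas + free catalyst → free catalyst + target (k = 3800 M⁻² min⁻¹)

The flask consumes 6.53 per catalyst charged, against the carried 6.18. In the flask, per free catalyst, making target outruns the loss to spent catalyst by a factor of 9.35 at 8.00 min, with [dissolved gas] at 0.00517 M and 16.2 % of the catalyst still free. The factor at [dissolved gas] of 12 mM is 21.7, but in the flask at 40.0 min, with [dissolved gas] at 0.0119 M, 0.114 % of the catalyst is free. A further flask charged with 0.038 M of free catalyst holds 3.42 of starting material per catalyst, below the carried count, which was reckoned for a charge of 9.4 mM. In that further flask starting material is the limiting reagent: at 80.0 min, 0.014 % of it remains, with 6.43 % of the catalyst still free.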